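The dihydropyran ring of the chroman is opened at C4–C4a and O1–C2 (chroman numbering). This leaves a prenylated orsellinate and a racemic C10 vinyl carbinol. The orsellinate's only free ring carbon (C4a, between two oxygens) is its most nucleophilic site. The feature exploited is C2. It carries O1, a methyl group and the 4-methylpenta-1,3-dienyl chain, so it is one tertiary end of a pentadienyl cation. One chiral Brønsted acid ionises the carbinol for Friedel–Crafts attack of C4a on the primary terminus (C4). It then re-protonates the resulting achiral triene at C3 and closes O1–C2 inside a chiral ion pair. Both carbinol enantiomers therefore converge on (R)-C2.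

Key step: step 4

Assumption: no model predicts the sense of induction of the chiral acid for this cation; the (R)-catalyst is written, both antipodes are available, and the antipode that delivers (2R) is the one to be used. Chroman numbering is O1, C2, C3, C4, C4a, C5–C8, C8a, with the side chain C1'–C4'.

Step 1
Reactants: 1 methyl 2,4-dihydroxy-6-methylbenzoate (methyl orsellinate)
Product: 2 methyl 3-bromo-4,6-dihydroxy-2-methylbenzoate
Conditions: NBS (1.0 equiv), MeCN, 0 °C
Reagents that add atoms: N-bromosuccinimide, O=C1CCC(=O)N1Br
Why: Electrophilic aromatic bromination of a 2,4-dihydroxybenzoate places Br para to the chelated 2-hydroxyl and ortho to the 4-hydroxyl (next to the methyl group) rather than between the two hydroxyls, and one equivalent of NBS at 0 °C should hold the reaction at the monobromide.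

Step 2
Reactants: 2 methyl 3-bromo-4,6-dihydroxy-2-methylbenzoate, 3 tributyl(3-methylbut-2-en-1-yl)stannane
Product: 4 methyl 4,6-dihydroxy-2-methyl-3-(3-methylbut-2-en-1-yl)benzoate
Conditions: Pd(PPh3)4 (5 mol %), 3 (1.5 equiv), DMF, 100 °C
Reagents that add atoms: none
Why: In this Stille (Kosugi–Migita) coupling of an aryl bromide with an allylstannane the prenyl group should transfer at its tin-bearing carbon to give the linear isomer, and the neutral medium tolerates the free phenols and the ester.

Step 3
Reactants: 5 (3E)-6-methylhepta-3,5-dien-2-one, 6 vinylmagnesium bromide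
Product: 7 rac-(4E)-3,7-dimethylocta-1,4,6-trien-3-ol
Conditions: THF, −78 → 0 °C; H2O quench; filtration through basic alumina, used without storage
Reagents that add atoms: none
Why: This is the 1,2-addition of a vinyl Grignard reagent to a conjugated dienone, the reaction type that converts ionones into vinyl-ionols, and the carbinol centre is left racemic on purpose because step 4 erases it.

Step 4
Reactants: 4 methyl 4,6-dihydroxy-2-methyl-3-(3-methylbut-2-en-1-yl)benzoate, 7 rac-(4E)-3,7-dimethylocta-1,4,6-trien-3-ol
Product: 9 methyl (2R)-5-hydroxy-2,7-dimethyl-2-[(1E)-4-methylpenta-1,3-dien-1-yl]-8-(3-methylbut-2-en-1-yl)-3,4-dihydro-2H-chromene-6-carboxylate, via trienylphenol 8 (not isolated)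
Conditions: (R)-3,3'-bis(2,4,6-triisopropylphenyl)-H8-BINOL N-triflylphosphoramide (10 mol %), 5 Å MS, toluene, 7 (1.3 equiv) added over 6 h, −30 → 0 °C; Et3N quench
Reagents that add atoms: none
Why: Proposed new method: the acid ionises either enantiomer of 7 to the same achiral heptatrienyl cation, the only unsubstituted ring carbon of 4 (between the two hydroxyls) attacks its unhindered primary terminus to make C4–C4a and the achiral triene 8, and protonation of 8 at C3 gives a pentadienyl cation with tertiary ends at C2 and C4' that the neighbouring hydroxyl captures at C2 to make O1–C2. The closest known reaction types are the acid-catalysed chroman condensation of phenols, resorcylate esters included, with tertiary vinyl carbinols and the chiral N-triflylphosphoramide-catalysed closure of phenols onto tertiary allyl cations that gives 2,2-disubstituted 2H-chromenes through contact ion pairs; their merger in one flask on a dienyl-extended cation is what is new. The dihydropyran ring closes 6-endo-trig (Markovnikov) with respect to C2=C3 of 8, and capture at C2' or C4' would need an eight- or ten-membered ring. C2 is the only new stereocentre and is controlled by the catalyst anion, which accepts a hydrogen bond from the attacking hydroxyl while it shields one face of the paired cation, so the racemate of 7 and any E/Z mixture at C2=C3 of 8 are funnelled into one configuration. The step needs the hydroxyl para to the ester to close the ring and the prenyl group to stay untouched: the other hydroxyl is tied up in the chelate with the ester carbonyl, and an isolated trisubstituted alkene is not protonated by an acid of this strength at or below 0 °C whereas the conjugated triene is. Slow addition of 7, molecular sieves and an amine quench at full conversion limit oligomerisation and the reversible ionisation of C2–O1 that would erode the ee.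

Step 5
Reactants: 9 methyl (2R)-5-hydroxy-2,7-dimethyl-2-[(1E)-4-methylpenta-1,3-dien-1-yl]-8-(3-methylbut-2-en-1-yl)-3,4-dihydro-2H-chromene-6-carboxylate
Product: 10 (2R)-5-hydroxy-2,7-dimethyl-2-[(1E)-4-methylpenta-1,3-dien-1-yl]-8-(3-methylbut-2-en-1-yl)-3,4-dihydro-2H-chromene-6-carboxylic acid
Conditions: KOH (10 equiv), THF/MeOH/H2O, 60 °C; then cold 1 M HCl to pH 4, EtOAc, 0 °C
Reagents that add atoms: potassium hydroxide, [K+].[OH-]
Why: This is the saponification of a chelated, doubly ortho-substituted salicylate ester, a reaction known on the closely related 5-hydroxy-7-methyl-2H-chromene-6-carboxylates; hydroxide leaves the diene, the prenyl group and the tertiary allylic aryl ether at C2 untouched, and cold acidification to pH 4 avoids ionisation at C2 and decarboxylation.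

Compound list
1 | methyl 2,4-dihydroxy-6-methylbenzoate (methyl orsellinate) | COC(=O)c1c(C)cc(O)cc1O | starting material
2 | methyl 3-bromo-4,6-dihydroxy-2-methylbenzoate | COC(=O)c1c(C)c(Br)c(O)cc1O | intermediate
3 | tributyl(3-methylbut-2-en-1-yl)stannane | CCCC[Sn](CCCC)(CCCC)CC=C(C)C | starting material
4 | methyl 4,6-dihydroxy-2-methyl-3-(3-methylbut-2-en-1-yl)benzoate | COC(=O)c1c(C)c(CC=C(C)C)c(O)cc1O | intermediate
5 | (3E)-6-methylhepta-3,5-dien-2-one | CC(=O)/C=C/C=C(C)C | starting material
6 | vinylmagnesium bromide | C=C[Mg]Br | starting material
7 | rac-(4E)-3,7-dimethylocta-1,4,6-trien-3-ol | C=CC(C)(O)/C=C/C=C(C)C | intermediate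
8 | methyl 3-[(2E,4E)-3,7-dimethylocta-2,4,6-trien-1-yl]-2,4-dihydroxy-6-methyl-5-(3-methylbut-2-en-1-yl)benzoate (trienylphenol, not isolated) | COC(=O)c1c(C)c(CC=C(C)C)c(O)c(C/C=C(C)/C=C/C=C(C)C)c1O | intermediate
9 | methyl (2R)-5-hydroxy-2,7-dimethyl-2-[(1E)-4-methylpenta-1,3-dien-1-yl]-8-(3-methylbut-2-en-1-yl)-3,4-dihydro-2H-chromene-6-carboxylate | CC(C)=C/C=C/[C@@]1(C)CCc2c(O)c(C(=O)OC)c(C)c(CC=C(C)C)c2O1 | intermediate
10 | (2R)-5-hydroxy-2,7-dimethyl-2-[(1E)-4-methylpenta-1,3-dien-1-yl]-8-(3-methylbut-2-en-1-yl)-3,4-dihydro-2H-chromene-6-carboxylic acid | CC(C)=C/C=C/[C@@]1(C)CCc2c(O)c(C(=O)O)c(C)c(CC=C(C)C)c2O1 | target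

Total step count: 5. Longest linear sequence: 4 steps (1 → 2 → 4 → 9 → 10).

Steps most likely to fail

Step 4. Three processes may spoil it:
- poor facial discrimination in the ion pair;
- loss of ee through reversible ionisation of the C2–O1 bond;
- oligomerisation of the polyenyl cation before the deactivated arene intercepts it.

The fallback sets out from 4 and 7. It joins them by the classical achiral chroman condensation (p-TsOH, 5 mol %, CH2Cl2, 0 °C, slow addition of 7), which should give the racemic chroman methyl ester F1. The stereocentre is then sorted instead of set. Preparative chromatography on a polysaccharide chiral stationary phase separates the (2R)-ester from the (2S)-chroman methyl ester F2. The route is rejoined at 9.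

Step 2. Three processes may spoil it:
- slow oxidative addition into the electron-rich, doubly ortho-substituted bromide;
- protodestannylation of the allylstannane by the acidic phenols;
- partial transfer through the γ-carbon of the prenyl group.

The fallback sets out from 2 and builds the prenyl group in two stages. An aqueous Suzuki–Miyaura allylation (allylboronic acid pinacol ester, Pd(dppf)Cl2, K3PO4, THF/H2O, 70 °C) tolerates phenoxides and has no regiochemical ambiguity. It should give methyl 3-allyl-4,6-dihydroxy-2-methylbenzoate F3. Cross-metathesis with excess 2-methylbut-2-ene (second-generation Grubbs catalyst, CH2Cl2, 40 °C) then installs the trisubstituted alkene. The route is rejoined at 4.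

Step 5. Attack of hydroxide on the hindered, phenoxide-deactivated carbonyl may be too slow. Forcing it invites decarboxylation or ionisation at C2 during the acidic work-up. The fallback sets out from 9 and attacks the O–CH3 carbon instead of the carbonyl. This is an SN2 dealkylation with lithium propane-1-thiolate (DMF or HMPA, rt), followed by cold acidification to pH 4. The route is rejoined at 10, and the detour makes no compound outside the list (none, F0).

Further compounds
F1 | step 4 | racemic methyl 5-hydroxy-2,7-dimethyl-2-[(1E)-4-methylpenta-1,3-dien-1-yl]-8-(3-methylbut-2-en-1-yl)-3,4-dihydro-2H-chromene-6-carboxylate | CC(C)=C/C=C/C1(C)CCc2c(O)c(C(=O)OC)c(C)c(CC=C(C)C)c2O1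
F2 | step 4 | methyl (2S)-5-hydroxy-2,7-dimethyl-2-[(1E)-4-methylpenta-1,3-dien-1-yl]-8-(3-methylbut-2-en-1-yl)-3,4-dihydro-2H-chromene-6-carboxylate | CC(C)=C/C=C/[C@]1(C)CCc2c(O)c(C(=O)OC)c(C)c(CC=C(C)C)c2O1
F3 | step 2 | methyl 3-allyl-4,6-dihydroxy-2-methylbenzoate | COC(=O)c1c(C)c(CC=C)c(O)cc1O
F0 | step 5 | none | none
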